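**Plan**

1. Ring numbering used throughout (that of the bicyclic intermediates): C1 = enone β-CH, C2 = C–CH2OH, C3 = C=O, C4 = CH–O(epoxyangeloyl), C5 = CH–iPr, C6 = CH–O(angeloyl). O7 is the oxygen on C4.
2. Retrosynthesis first cuts the two acyl–O bonds (O7–acyl, then C6–O–acyl). The enabling feature is that O7 on C4 lies 1,4 across the carbocycle from C1, the β-carbon of the C1=C2–C3=O enone. The 4-oxy-enone is therefore the β-eliminated form of a 7-oxabicyclo[2.2.1]hept-2-ene whose C2=C3 bond is a C3 enol ether, and O7 is re-tied to C1.
3. The bicycle is cut at C1–C2 and C3–C4 in one retro-[4+2] event. This gives 3-isopropylfuran (C1, C6, C5, C4, O7) and methyl 3-bromopropiolate (C2, C3, ester carbon = future CH2OH, Br = placeholder for the C3 oxygen).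
4. Forward order: furan ring (bought as 3-bromofuran), then carbocycle and second oxacycle together in the cycloaddition, then Br/OMe exchange. C5=C6 is then functionalised while C2=C3 stays sp2 (empty endo pocket), followed by angelate, bridge cut (enone + free C4–OH), epoxyangelate and desilylation.
5. Stereochemistry: the chiral Lewis acid of the cycloaddition sets C4 and the relay centre C1. C5 and C6 are relayed from the bridge by two exo-face attacks (hydroboration puts iPr endo, hydride on the C6 ketone puts O endo). The epoxy acid comes from a Sharpless epoxidation (L-(+)-DET) of angelyl alcohol, and the Z-alkene is bought with angelic acid.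

Key step: step 6

Assumption: the sense of induction of the catalyst class used in step 6 is not established for alkynoates. The (S)-catalyst is written for the (1R,4S)-cycloadduct, and the mirror-image catalyst from (R)-diphenylprolinol would be taken if the opposite sense is found.

**Route**

Step 1
Reactants: 1 angelic acid ((Z)-2-methylbut-2-enoic acid)
Product: 2 angelyl alcohol ((Z)-2-methylbut-2-en-1-ol)
Conditions: LiAlH4, Et2O, 0 °C → rt; then H2O
Reagents that add atoms: none
Why: Hydride reduction of the carboxylic acid with LiAlH4 stops at the primary allylic alcohol and touches neither the trisubstituted alkene nor its Z geometry, because hydride adds 1,2 to the carboxylate and the alkene offers no conjugate pathway at this temperature.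

Step 2
Reactants: 2 angelyl alcohol
Product: 3 (2S,3R)-2,3-epoxy-2-methylbutan-1-ol
Conditions: Ti(OiPr)4 (10 mol %), L-(+)-diethyl tartrate (12 mol %), t-BuOOH, 4 Å molecular sieves, CH2Cl2, −20 °C
Reagents that add atoms: tert-butyl hydroperoxide, CC(C)(C)OO
Why: Sharpless asymmetric epoxidation: the titanium–L-(+)-tartrate complex binds the allylic alkoxide and t-BuOOH and delivers oxygen to the alkene face that gives the (2S)-epoxy alcohol, while the syn addition carries the Z geometry into the cis relation of CH2OH and the C3 methyl group, i.e. (2S,3R).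

Step 3
Reactants: 3 (2S,3R)-2,3-epoxy-2-methylbutan-1-ol
Product: 4 (2R,3R)-2,3-epoxy-2-methylbutanoic acid (epoxyangelic acid)
Conditions: RuCl3·xH2O (2 mol %), NaIO4, MeCN/EtOAc/H2O, 0 °C → rt
Reagents that add atoms: sodium periodate, [Na+].[O-]I(=O)(=O)=O
Why: Ruthenium tetroxide generated catalytically from RuCl3 and NaIO4 oxidises the primary alcohol through the aldehyde hydrate to the acid without opening the epoxide, so both stereocentres are kept (the C2 descriptor changes from S to R only because the CIP ranking changes).

Step 4
Reactants: 5 3-bromofuran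
Product: 6 3-isopropylfuran
Conditions: iPrMgCl, PdCl2(dppf) (2 mol %), Et2O, 0 °C → rt; distillation
Reagents that add atoms: isopropylmagnesium chloride, CC(C)[Mg]Cl
Why: Kumada–Corriu cross-coupling, in which the wide bite angle of dppf speeds reductive elimination from the secondary alkylpalladium intermediate past β-hydride elimination, so that isopropyl is transferred without isomerisation to n-propyl.

Step 5
Reactants: 7 methyl propiolate
Product: 8 methyl 3-bromopropiolate
Conditions: NBS, AgNO3 (10 mol %), acetone, rt
Reagents that add atoms: N-bromosuccinimide, O=C1CCC(=O)N1Br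
Why: Silver-catalysed electrophilic bromination of a terminal alkyne, in which the silver acetylide formed with AgNO3 is brominated at carbon by NBS, is a standard route to 1-bromoalkynes and leaves the ester untouched.

Step 6
Reactants: 6 3-isopropylfuran; 8 methyl 3-bromopropiolate
Product: 9 methyl (1R,4S)-3-bromo-5-isopropyl-7-oxabicyclo[2.2.1]hepta-2,5-diene-2-carboxylate
Conditions: (S)-3,3-diphenyl-1-(o-tolyl)tetrahydro-1H,3H-pyrrolo[1,2-c][1,3,2]oxazaborole (20 mol %) protonated with Tf2NH (18 mol %), CH2Cl2, −60 → −40 °C; chromatography
Reagents that add atoms: none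
Why: Proposed new method: boron of the cationic oxazaborolidine binds the ester carbonyl lone pair that lies syn to the slim alkynyl group, lowers the ynoate LUMO and should let a concerted, asynchronous [4π+2π] cycloaddition (C3–C4 bond leading) run far below the about 80 °C that the uncatalysed reaction needs, so that no racemic background competes. The closest known reaction types are the thermal Diels–Alder reaction of alkylfurans with methyl 3-bromopropiolate, the enantioselective Diels–Alder reactions of furan with acrylic dienophiles under chiral boron or copper Lewis acids, and those of cyclopentadienes with alkynyl ketones, alkynals and propiolamides under the same kind of catalyst; new is only the pairing of a furan with a haloalkynoate under such a catalyst. Both σ-bonds form suprafacially on one face of the furan in an intermolecular cycloaddition mode, which closes at once the six-membered carbocycle C1–C6 and the second five-membered oxacycle O7–C1–C2–C3–C4 of the 7-oxabicyclo[2.2.1]heptadiene. The new stereocentres C1 and C4 are locked cis to one another by the bridge and their absolute sense is set by the catalyst, whose aryl groups screen one face of the bound ynoate and leave room for the small O7 side of the furan next to boron; C4 stays in the target, C1 serves as a relay and is flattened in step 13. Regioselectivity is the selectivity most needed: the furan α-carbon next to the isopropyl group (C4) carries the largest HOMO coefficient and bonds to the β-carbon of the ynoate (C3, C–Br), the "para" orientation of isopropyl and ester, and Lewis-acid polarisation should sharpen this bias. Friedel–Crafts-type conjugate addition of the furan and acid-induced aromatisation of 9 are held back by the low temperature and by the ester and bromine on C2=C3, which destabilise the cation that C–O7 ionisation would give.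

Step 7
Reactants: 9 bromo-diene ester
Product: 10 methyl (1R,4S)-5-isopropyl-3-methoxy-7-oxabicyclo[2.2.1]hepta-2,5-diene-2-carboxylate
Conditions: NaOMe (1.0 equiv), THF, −40 → 0 °C
Reagents that add atoms: sodium methoxide, [Na+].[O-]C
Why: Addition–elimination at the β-carbon of the β-bromoacrylate unit (methoxide adds to C3, the ester enolate expels bromide), and since the single equivalent of methoxide ends as NaBr no base is left to add a second methanol to the strained push–pull alkene; C1 and C4 are not touched.

Step 8
Reactants: 10 methoxy-diene ester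
Product: 12 methyl (1S,4S,5R,6R)-6-exo-hydroxy-5-endo-isopropyl-3-methoxy-7-oxabicyclo[2.2.1]hept-2-ene-2-carboxylate, via exo-C6 monoalkylborane 11 (not isolated)
Conditions: BH3·THF, THF, 0 °C; then 30 % H2O2, aq NaOAc, 0 °C
Reagents that add atoms: borane (used as BH3·THF), B (boron, into 11 only); hydrogen peroxide, OO
Why: Hydroboration–oxidation: borane picks the strained, electron-richer trisubstituted C5=C6 bond over the tetrasubstituted push–pull C2=C3 bond and adds syn from the exo face (the side of O7) with boron on the less substituted C6, which pushes the isopropyl group on C5 into the endo position opposite the flat C3, and the C–B bond is oxidised with retention to the exo alcohol.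

Step 9
Reactants: 12 exo-alcohol
Product: 13 methyl (1S,4S,5S)-5-endo-isopropyl-3-methoxy-6-oxo-7-oxabicyclo[2.2.1]hept-2-ene-2-carboxylate
Conditions: Dess–Martin periodinane, CH2Cl2, 0 °C → rt
Reagents that add atoms: none
Why: Dess–Martin oxidation works without base, so that the C6 ketone is formed without epimerising the adjacent endo-isopropyl centre C5 and without β-elimination of O7 from C4.

Step 10
Reactants: 13 keto ester
Product: 14 (1S,4S,5R,6S)-2-(hydroxymethyl)-5-endo-isopropyl-3-methoxy-7-oxabicyclo[2.2.1]hept-2-en-6-endo-ol
Conditions: iBu2AlH (5 equiv), CH2Cl2, −78 °C; aq potassium sodium tartrate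
Reagents that add atoms: none
Why: iBu2AlH reduces the C6 ketone from the open exo face (the endo face is closed by the C2=C3 bridge and the endo isopropyl group), which sets the endo C6–OH cis to isopropyl, and in the same operation reduces the vinylogous carbonate ester 1,2 to the allylic alcohol, whose acid-labile 3-methoxyallyl alcohol unit survives the non-acidic work-up.

Step 11
Reactants: 14 diol
Product: 15 (1S,4S,5R,6S)-2-[(tert-butyldiphenylsilyloxy)methyl]-5-endo-isopropyl-3-methoxy-7-oxabicyclo[2.2.1]hept-2-en-6-endo-ol
Conditions: TBDPSCl (1.05 equiv), imidazole, CH2Cl2, 0 °C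
Reagents that add atoms: tert-butyl(chloro)diphenylsilane, CC(C)(C)[Si](Cl)(c1ccccc1)c1ccccc1
Why: Steric differentiation in silylation: the bulky TBDPSCl reacts with the primary allylic hydroxyl far faster than with the secondary hydroxyl buried in the endo pocket next to isopropyl.

Step 12
Reactants: 15 silyl ether alcohol; 1 angelic acid
Product: 18 C6-endo angelate of 15, via angelic 2,4,6-trichlorobenzoic anhydride 16 (not isolated), via lithium alkoxide 17 (not isolated)
Conditions: (a) 1, 2,4,6-Cl3C6H2COCl, Et3N, THF, 0 °C → rt, filter; (b) 15, LiN(SiMe3)2, THF, −78 °C; (c) solution of 16 added, −78 → 0 °C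
Reagents that add atoms: 2,4,6-trichlorobenzoyl chloride, O=C(Cl)c1c(Cl)cc(Cl)cc1Cl (into 16 only); lithium hexamethyldisilazide, [Li+].C[Si](C)(C)[N-][Si](C)(C)C (lithium, into 17 only)
Why: Yamaguchi-type mixed-anhydride acylation of a preformed lithium alkoxide: the alkoxide attacks the less hindered angeloyl carbonyl of 16 at low temperature, and because no nucleophilic catalyst such as DMAP can add reversibly to the enoyl unit the Z geometry should be conserved, while C6 keeps its configuration since its C–O bond is not touched.

Step 13
Reactants: 18 angelate enol ether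
Product: 20 (4S,5S,6R)-6-angeloyloxy-4-hydroxy-5-isopropyl-2-[(tert-butyldiphenylsilyloxy)methyl]cyclohex-1-en-3-one (route numbering), via trimethylsilyl ether 19 (not isolated)
Conditions: Me3SiOTf, 2,6-lutidine, CH2Cl2, −78 → −20 °C; H2O; then citric acid, MeOH, 0 °C
Reagents that add atoms: trimethylsilyl triflate, C[Si](C)(C)OS(=O)(=O)C(F)(F)F (silyl group, into 19 only); water, O
Why: Silyl-triflate-induced opening of the oxa-bridge, the reaction type known for 7-oxanorbornan-2-ones through their silyl enol ethers and related to the unmasking of Danishefsky-diene adducts: Me3Si+ binds the most accessible and basic ether oxygen O7, the C3 enol ether pushes out the C1–O7 bond to give a methoxyallyl cation held as its lutidinium salt, water turns this into the C1=C2–C3=O enone and methanol, and mild methanolysis frees the C4–OH, whose configuration (the C4–O7 bond is never broken) and those of C5 and C6 are kept.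

Step 14
Reactants: 20 hydroxy-enone; 4 (2R,3R)-epoxyangelic acid
Product: 21 (4S,5R,6R)-6-angeloyloxy-4-[(2R,3R)-2,3-epoxy-2-methylbutanoyloxy]-5-isopropyl-2-[(tert-butyldiphenylsilyloxy)methyl]cyclohex-1-en-3-one (route numbering)
Conditions: DIC, DMAP (10 mol %), CH2Cl2, 0 °C
Reagents that add atoms: none
Why: Steglich esterification (carbodiimide activation of 4, acyl transfer by DMAP) acylates the only free hydroxyl, the equatorial C4–OH, with retention at C4 and at both epoxide carbons, the electron-poor glycidic epoxide being inert to these conditions.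

Step 15
Reactants: 21 silyl-protected diester
Product: 22 target, (4S,5R,6R)-6-angeloyloxy-4-[(2R,3R)-2,3-epoxy-2-methylbutanoyloxy]-2-(hydroxymethyl)-5-isopropylcyclohex-1-en-3-one (route numbering)
Conditions: HF·pyridine, pyridine, THF, 0 °C → rt
Reagents that add atoms: none
Why: Fluoride-driven cleavage of the Si–O bond with pyridine-buffered HF·pyridine is neither basic enough to trigger acyl migration or β-elimination in the diacyloxy-enone nor acidic enough to open the ester-deactivated epoxide, and it touches no stereocentre.

**Compound list**

1 | angelic acid, (Z)-2-methylbut-2-enoic acid | C/C=C(/C)C(=O)O | starting material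
2 | angelyl alcohol, (Z)-2-methylbut-2-en-1-ol | C/C=C(/C)CO | intermediate
3 | (2S,3R)-2,3-epoxy-2-methylbutan-1-ol | OC[C@]1(C)O[C@@H]1C | intermediate
4 | (2R,3R)-2,3-epoxy-2-methylbutanoic acid | OC(=O)[C@]1(C)O[C@@H]1C | intermediate
5 | 3-bromofuran | Brc1ccoc1 | starting material
6 | 3-isopropylfuran | CC(C)c1ccoc1 | intermediate
7 | methyl propiolate | C#CC(=O)OC | starting material
8 | methyl 3-bromopropiolate | BrC#CC(=O)OC | intermediate
9 | methyl (1R,4S)-3-bromo-5-isopropyl-7-oxabicyclo[2.2.1]hepta-2,5-diene-2-carboxylate | COC(=O)C1=C(Br)[C@H]2O[C@@H]1C=C2C(C)C | intermediate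
10 | methyl (1R,4S)-5-isopropyl-3-methoxy-7-oxabicyclo[2.2.1]hepta-2,5-diene-2-carboxylate | COC(=O)C1=C(OC)[C@H]2O[C@@H]1C=C2C(C)C | intermediate
11 | exo-C6 monoalkylborane of 10 (BH2 exo on C6, iPr endo on C5) | COC(=O)C1=C(OC)[C@H]2O[C@@H]1[C@H](B)[C@H]2C(C)C | intermediate (not isolated)
12 | methyl (1S,4S,5R,6R)-6-exo-hydroxy-5-endo-isopropyl-3-methoxy-7-oxabicyclo[2.2.1]hept-2-ene-2-carboxylate | COC(=O)C1=C(OC)[C@H]2O[C@@H]1[C@H](O)[C@H]2C(C)C | intermediate
13 | methyl (1S,4S,5S)-5-endo-isopropyl-3-methoxy-6-oxo-7-oxabicyclo[2.2.1]hept-2-ene-2-carboxylate | COC(=O)C1=C(OC)[C@H]2O[C@@H]1C(=O)[C@H]2C(C)C | intermediate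
14 | (1S,4S,5R,6S)-2-(hydroxymethyl)-5-endo-isopropyl-3-methoxy-7-oxabicyclo[2.2.1]hept-2-en-6-endo-ol | OCC1=C(OC)[C@H]2O[C@@H]1[C@@H](O)[C@H]2C(C)C | intermediate
15 | primary TBDPS ether of 14 | CC(C)(C)[Si](OCC1=C(OC)[C@H]2O[C@@H]1[C@@H](O)[C@H]2C(C)C)(c1ccccc1)c1ccccc1 | intermediate
16 | angelic 2,4,6-trichlorobenzoic anhydride | C/C=C(/C)C(=O)OC(=O)c1c(Cl)cc(Cl)cc1Cl | intermediate (not isolated)
17 | lithium C6-alkoxide of 15 | [Li+].CC(C)(C)[Si](OCC1=C(OC)[C@H]2O[C@@H]1[C@@H]([O-])[C@H]2C(C)C)(c1ccccc1)c1ccccc1 | intermediate (not isolated)
18 | C6-endo angelate of 15 | CC(C)(C)[Si](OCC1=C(OC)[C@H]2O[C@@H]1[C@@H](OC(=O)/C(C)=C\C)[C@H]2C(C)C)(c1ccccc1)c1ccccc1 | intermediate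
19 | (4S,5R,6R)-6-angeloyloxy-5-isopropyl-4-(trimethylsilyloxy)-2-[(TBDPS-oxy)methyl]cyclohex-1-en-3-one (route numbering) | C/C=C(/C)C(=O)O[C@@H]1C=C(CO[Si](c2ccccc2)(c2ccccc2)C(C)(C)C)C(=O)[C@@H](O[Si](C)(C)C)[C@@H]1C(C)C | intermediate (not isolated)
20 | (4S,5S,6R)-6-angeloyloxy-4-hydroxy-5-isopropyl-2-[(TBDPS-oxy)methyl]cyclohex-1-en-3-one (route numbering) | C/C=C(/C)C(=O)O[C@@H]1C=C(CO[Si](c2ccccc2)(c2ccccc2)C(C)(C)C)C(=O)[C@@H](O)[C@@H]1C(C)C | intermediate
21 | (4S,5R,6R)-6-angeloyloxy-4-[(2R,3R)-2,3-epoxy-2-methylbutanoyloxy]-5-isopropyl-2-[(TBDPS-oxy)methyl]cyclohex-1-en-3-one (route numbering) | C/C=C(/C)C(=O)O[C@@H]1C=C(CO[Si](c2ccccc2)(c2ccccc2)C(C)(C)C)C(=O)[C@@H](OC(=O)[C@]2(C)O[C@@H]2C)[C@@H]1C(C)C | intermediate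
22 | CNP0293054.1 | C/C=C(/C)C(=O)O[C@@H]1C=C(CO)C(=O)[C@@H](OC(=O)[C@]2(C)O[C@@H]2C)[C@@H]1C(C)C | target

**Step count**

Total step count: 15. Longest linear sequence: 11 (step 4 or 5, then steps 6–15).

**Steps most likely to fail**

**Step 6.** The linear ynoate offers the catalyst only one contact point, so facial discrimination may be poor. Regiocontrol by a single alkyl group may be weak. The strong Lewis acid may drive conjugate addition of the furan or aromatisation of the adduct.

The fallback uses known chemistry, sets out from 6 and 8 and comes back at 9. The two components are heated without catalyst in toluene at 80 °C (thermal Diels–Alder reaction) and the minor regioisomer is removed by chromatography. The racemate consists of 9 and its mirror image methyl (1S,4R)-3-bromo-5-isopropyl-7-oxabicyclo[2.2.1]hepta-2,5-diene-2-carboxylate F1. It is resolved by preparative supercritical-fluid chromatography on an amylose tris(3,5-dimethylphenylcarbamate) phase.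

**Step 13.** The silyl cation may activate the exocyclic CH2–OSi oxygen instead of O7, with loss of the silyloxy group. Proton loss from the methoxyallyl cation may lead to loss of angelic acid and aromatisation, or to scrambling at C4.

The fallback sets out from 18 and comes back at 20. It replaces the Lewis-acid pull by hydrolysis followed by a base push. Dilute aqueous HCl in THF hydrolyses the enol ether to the bridged ketone 6-endo-angeloyloxy-2-[(tert-butyldiphenylsilyloxy)methyl]-5-endo-isopropyl-7-oxabicyclo[2.2.1]heptan-3-one F2. This is obtained as C2 epimers, and the exo-CH2OSi epimer is drawn. It is then opened by E1cB elimination of O7 from C1 with DBU in CH2Cl2.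

**Step 12.** Acylation of the alkoxide in the crowded endo pocket may be slow. This would leave time for Z-to-E isomerisation of the acyl donor or for attack at the aroyl carbonyl.

The fallback sets out from 15 and comes back at 18. It builds the Z-alkene on the substrate. Alcohol 15 is esterified with 2-[bis(2,2,2-trifluoroethoxy)phosphoryl]propanoic acid (DIC, stoichiometric DMAP, which is harmless here because no alkene geometry is at stake). This gives the C6-endo 2-[bis(2,2,2-trifluoroethoxy)phosphoryl]propanoate of 15 F3. A Still–Gennari olefination with acetaldehyde (KN(SiMe3)2, 18-crown-6, THF, −78 °C) then gives the (Z)-2-methylbut-2-enoate.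

**Further compounds**

F1 | step 6 | methyl (1S,4R)-3-bromo-5-isopropyl-7-oxabicyclo[2.2.1]hepta-2,5-diene-2-carboxylate | COC(=O)C1=C(Br)[C@@H]2O[C@H]1C=C2C(C)C
F2 | step 13 | 6-endo-angeloyloxy-2-[(tert-butyldiphenylsilyloxy)methyl]-5-endo-isopropyl-7-oxabicyclo[2.2.1]heptan-3-one (exo-CH2OSi epimer drawn) | CC(C)(C)[Si](OC[C@H]1C(=O)[C@H]2O[C@@H]1[C@@H](OC(=O)/C(C)=C\C)[C@H]2C(C)C)(c1ccccc1)c1ccccc1
F3 | step 12 | C6-endo 2-[bis(2,2,2-trifluoroethoxy)phosphoryl]propanoate of 15 (epimers at the phosphonate carbon) | CC(C)(C)[Si](OCC1=C(OC)[C@H]2O[C@@H]1[C@@H](OC(=O)C(C)P(=O)(OCC(F)(F)F)OCC(F)(F)F)[C@H]2C(C)C)(c1ccccc1)c1ccccc1
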